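The slowness to be read here is that of material leaving starting material and target for something unseen, and the cedar run, which is the very flask asked about followed so far, lets that slowness be read as a time.

- cedar: starting material 0.050 M (fed, over 5.0 min); second substrate 1 equiv; gas 16 mM (held); the very flask that is asked about, followed so far; the fed solution adds 0.10 times the starting volume
- flask: starting material 0.050 M (fed, over 5.0 min); second substrate 1.00 equiv; gas 16 mM (held); time 4.0 h; the fed solution adds 0.10 times the starting volume

cedar run (percent of the starting material charged)

| time / min | target / % | starting material / % |
|---|---|---|
| 4.00 | 3.8 | 76.2 |
| 10.0 | 12.9 | 83.4 |
| 20.0 | 16.6 | 68.9 |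
| 30.0 | 15.6 | 57.5 |
| 40.0 | 14.1 | 49.2 |

(standard deviation of a reading: 0.3 percentage points)

- charges are per starting volume, the dose included; the dosed solution carries all of it
- the analysis behind the earlier runs scatters by 0.3 percentage points, standard deviation
- at the start none of the gas is in solution
- percentages count the whole charge, also what has not yet gone in

- time, not beyond 4.0 h, at which the flask holds most target
- the amount of target, in percent of the starting material charged, at that time

Between 20.0 min and 40.0 min, long after the feed has ended, starting material and target together fall by 22 percentage points, while target stands near 15.6%. Read as a one-way, first-order drain on target, this gives a loss half-life of 9.74 min.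

The bench rule says that target peaks where what enters equals what leaves. Take the fall of starting material as what enters. With target at its highest reading, 16.6%, the loss half-life then gives a loss of 12 points per 10.0 min. Starting material falls by 15 points from 10.0 min to 20.0 min, more than that loss, but by 11 points in the next span, less than it. Interpolating between the middles of those spans, this reckoning puts the peak at 0.395 h, with a height near the cedar reading of 16.6%.

The rule's border is the end of the readings. The time allowed is 6.00 times the time of the last reading, and at that last reading the unseen material is already 2.60 times target. That the loss runs one way is an assumption of this reckoning, not a reading.

The forecast reasons alike, “The peak falls where formation equals loss.”, and gives 16.8% at 0.37 h, earlier than the reckoning here.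

The flask gives 16.5% at 0.361 h.

    starting material + partner ⇌ target (K = 37.0 M⁻¹, k = 0.0348 M⁻¹ s⁻¹)
    second substrate + partner → second product (k = 0.0596 M⁻¹ s⁻¹)
    target ⇌ isomer of the product (K = 27.4, k = 0.00123 s⁻¹)
    gas ⇌ partner, rate k4*(csat - [partner]) (kL = 0.0285 s⁻¹)

Target and isomer of the product relax into each other with a half-life of 0.151 h, short against the 4.0 h allowed. That allowance is 24.6 loss half-lives, yet at its end the flask holds 3.63% of target beside 89.6% of isomer of the product. The neighbouring flask, the same recipe read at 15 h, or 92.4 loss half-lives, has passed from kinetic to thermodynamic control: it holds 3.32% of target, and isomer of the product stands at 27.4 times that.

(The runs are calculated for substances that don't exist, noise included.)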